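**Retrosynthetic overview**
1. Last bond: interflavanyl C4–C8. The upper unit reacts as the C4 quinone methide of a 2,3-trans-flavan-3-ol, the lower unit as C8 of a 2,3-cis-flavan-3-ol; no protecting groups are carried.
2. Upper heterocycle (the only ring made, and made first): chalcone 1 → flavanone 2 by enantioselective 6-endo phenol oxa-Michael closure of the O1–C2 bond, the chalcone isomerase event.
3. The C3 oxygen goes onto the closed ring: 2 → (3, 4) → dihydroflavonol 5 (flavanone 3-hydroxylase equivalent).
4. Lower unit: the heterocycle is bought in flavonol 6; 6 → (7) → flavylium 8 → (9) → 2,3-cis-flavan-3-ol 10 by hydride transfers (anthocyanidin reductase equivalent).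
5. Union: 5 → flavan-3,4-diol 11 → quinone methide 12, captured by 10 → 13.

Assumption: 1 and 6 are bought as bulk catalogue flavonoids; the sense of induction of the catalyst in step 4 is assigned by analogy and would be confirmed on a first run (the (S,S) antipode is equally available); in step 1 the squaramide that gives the drawn configuration is chosen on a first run (both pseudoenantiomers are equally available).

**Step 1**
Reactants: 1 isoliquiritigenin [(E)-1-(2,4-dihydroxyphenyl)-3-(4-hydroxyphenyl)prop-2-en-1-one]
Product: 2 (S)-liquiritigenin [(2S)-7-hydroxy-2-(4-hydroxyphenyl)chroman-4-one]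
Conditions: quinidine- or quinine-derived 3,5-bis(trifluoromethyl)phenyl squaramide (20 mol %, the pseudoenantiomer that gives the (2S) product), 2-MeTHF, 4 Å MS, 0 → 20 °C, stopped at ca. 85 % conversion; chromatography (1 recycled), recrystallisation
Reagents that add atoms: none
Why: Proposed new method: the quinuclidine nitrogen acts as general base on the chelated 2'-OH while the squaramide N–H pair binds the enone carbonyl (the division of labour in the active site of chalcone isomerase), so the phenol adds 6-endo-trig to one face of C-β under kinetic control and sets C2 as S; the closest known reaction is the cinchona-base-catalysed enantioselective intramolecular oxa-Michael cyclisation of 2'-hydroxychalcones to flavanones, extended here to a chalcone with free 4- and 4'-OH groups.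

**Step 2**
Reactants: 2 (S)-liquiritigenin
Product: 5 (2R,3R)-garbanzol [(2R,3R)-3,7-dihydroxy-2-(4-hydroxyphenyl)chroman-4-one; 2,3-trans], via tris-TMS silyl enol ether 3 (not isolated), via tris-TMS dihydroflavonol 4 (not isolated)
Conditions: TMSOTf (4 equiv), Et3N (5 equiv), CH2Cl2, 0 °C; evaporate, hexane, filter under Ar; DMDO (1.1 equiv), acetone/CH2Cl2, −40 → 0 °C; 1 M HCl, THF/H2O, rt
Reagents that add atoms: dimethyldioxirane (DMDO), CC1(C)OO1; trimethylsilyl triflate (TMSOTf), C[Si](C)(C)OS(=O)(=O)C(F)(F)F (silicon stays only in 3 and 4)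
Why: Rubottom oxidation on a transiently per-silylated substrate: soft enolisation gives the silyl enol ether without opening the pyranone ring, DMDO epoxidises C3=C4 on the face anti to the C2 aryl group and 1,4-silyl shift gives the α-silyloxy ketone, so the new C3–O bond is trans to the aryl (3R, also the thermodynamically preferred epimer), and dilute acid removes all three TMS groups.

**Step 3**
Reactants: 6 kaempferol [3,5,7-trihydroxy-2-(4-hydroxyphenyl)chromen-4-one]
Product: 8 pelargonidin chloride [3,5,7-trihydroxy-2-(4-hydroxyphenyl)chromenylium chloride], via flav-2-ene-3,4-diol 7 (not isolated)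
Conditions: Zn(Hg), 3 % HCl in MeOH, 20 °C, Ar; XAD-7, precipitation from MeOH–HCl/Et2O
Reagents that add atoms: hydrogen chloride, Cl (supplies the chloride counter-ion)
Why: Dissolving-metal (Clemmensen-type) reduction of the vinylogous-ester carbonyl, the classical flavonol-to-anthocyanidin conversion: zinc delivers two electrons to the protonated C4 carbonyl, and the resulting carbinol loses water in the acid to give the aromatic flavylium chloride, with no stereocentre left in the product.

**Step 4**
Reactants: 8 pelargonidin chloride
Product: 10 (−)-epiafzelechin [(2R,3R)-2-(4-hydroxyphenyl)chroman-3,5,7-triol; 2,3-cis], via flavan-3-one 9 (not isolated)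
Conditions: RuCl(p-cymene)[(R,R)-TsDPEN] (2 mol %), HCO2H/Et3N (5:2), DMF, 30 °C, Ar, slow addition of 8
Reagents that add atoms: none
Why: Proposed new method: Ru–H first transfers hydride to the flavylium cation (C4 or C2), the resulting 3-enol tautomerises to flavan-3-one 9 whose C2–H (α-keto, benzylic, α-oxy) epimerises fast in HCO2H/Et3N, and the bifunctional Ru–H/N–H catalyst then reduces the C3 carbonyl from the face anti to the C2 aryl of the matched (2R)-ketone, setting 3R by catalyst control and 2R by dynamic kinetic resolution with 2,3-cis geometry; the closest known reactions are Noyori–Ikariya asymmetric transfer hydrogenation with dynamic kinetic resolution of α-substituted cyclic ketones and the cis-selective hydride reduction of flavan-3-ones, and the sequence is the two hydride transfers of anthocyanidin reductase.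

**Step 5**
Reactants: 5 (2R,3R)-garbanzol; 10 (−)-epiafzelechin
Product: 13 guibourtinidol-(4α→8)-epiafzelechin [(2R,3S,4S)-2-(4-hydroxyphenyl)-4-[(2R,3R)-3,5,7-trihydroxy-2-(4-hydroxyphenyl)chroman-8-yl]chroman-3,7-diol], via flavan-3,4-diol 11 (not isolated), via quinone methide 12 (not isolated)
Conditions: NaBH4 (2 equiv), EtOH, 0 °C → rt, N2; then 10 (3 equiv), aq HCl to 0.1 M, 25 °C, 24 h; Sephadex LH-20 (EtOH), then C18 HPLC (removes 4β→8 and 4α→6 isomers, returns excess 10)
Reagents that add atoms: none
Why: NaBH4 reduces the C4 ketone to flavan-3,4-diol 11, which in dilute acid ionises to the 7-oxygen-stabilised C4 cation (quinone methide 12) that alkylates the most nucleophilic carbon, C8, of the phloroglucinol ring of 10 (Friedel–Crafts-type flavan-4-yl transfer, the biomimetic leucoanthocyanidin condensation), the arene approaching the sofa-shaped cation anti to the C3 hydroxyl so that C4 becomes S (4α, 3,4-trans, expected about 2–3:1 over 4β), while the resorcinol ring of the upper unit is too weak a nucleophile to compete and the 5-deoxy interflavanyl bond does not re-ionise.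

**Compound list**
1 | isoliquiritigenin, (E)-1-(2,4-dihydroxyphenyl)-3-(4-hydroxyphenyl)prop-2-en-1-one | O=C(/C=C/c1ccc(O)cc1)c1ccc(O)cc1O | starting material
2 | (S)-liquiritigenin, (2S)-7-hydroxy-2-(4-hydroxyphenyl)chroman-4-one | O=C1C[C@@H](c2ccc(O)cc2)Oc2cc(O)ccc12 | intermediate
3 | (2S)-4,7-bis(trimethylsilyloxy)-2-[4-(trimethylsilyloxy)phenyl]-2H-chromene | C[Si](C)(C)OC1=C[C@@H](c2ccc(O[Si](C)(C)C)cc2)Oc2cc(O[Si](C)(C)C)ccc12 | intermediate
4 | (2R,3R)-3,7-bis(trimethylsilyloxy)-2-[4-(trimethylsilyloxy)phenyl]chroman-4-one | O=C1[C@H](O[Si](C)(C)C)[C@@H](c2ccc(O[Si](C)(C)C)cc2)Oc2cc(O[Si](C)(C)C)ccc12 | intermediate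
5 | (2R,3R)-garbanzol, (2R,3R)-3,7-dihydroxy-2-(4-hydroxyphenyl)chroman-4-one (2,3-trans) | O=C1[C@H](O)[C@@H](c2ccc(O)cc2)Oc2cc(O)ccc12 | intermediate
6 | kaempferol, 3,5,7-trihydroxy-2-(4-hydroxyphenyl)chromen-4-one | O=c1c(O)c(-c2ccc(O)cc2)oc2cc(O)cc(O)c12 | starting material
7 | 2-(4-hydroxyphenyl)-4H-chromene-3,4,5,7-tetrol (C4 carbinol, racemic, transient) | OC1C(O)=C(c2ccc(O)cc2)Oc2cc(O)cc(O)c12 | intermediate
8 | pelargonidin chloride, 3,5,7-trihydroxy-2-(4-hydroxyphenyl)chromenylium chloride | Oc1ccc(cc1)-c1[o+]c2cc(O)cc(O)c2cc1O.[Cl-] | intermediate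
9 | 5,7-dihydroxy-2-(4-hydroxyphenyl)chroman-3-one (C2 configurationally labile, drawn without descriptor) | O=C1Cc2c(O)cc(O)cc2OC1c1ccc(O)cc1 | intermediate
10 | (−)-epiafzelechin, (2R,3R)-2-(4-hydroxyphenyl)chroman-3,5,7-triol (2,3-cis) | Oc1ccc(cc1)[C@H]1Oc2cc(O)cc(O)c2C[C@H]1O | intermediate
11 | guibourtacacidin, (2R,3S,4R)-2-(4-hydroxyphenyl)chroman-3,4,7-triol (2,3-trans-3,4-trans, major C4 epimer) | O[C@@H]1c2ccc(O)cc2O[C@H](c2ccc(O)cc2)[C@H]1O | intermediate
12 | (2R,3S)-3-hydroxy-2-(4-hydroxyphenyl)-2,3-dihydrochromen-7-one (A-ring quinone methide; O-protonated form = C4 cation) | O=C1C=CC2=C[C@H](O)[C@@H](c3ccc(O)cc3)OC2=C1 | intermediate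
13 | guibourtinidol-(4α→8)-epiafzelechin, (2R,3S,4S)-2-(4-hydroxyphenyl)-4-[(2R,3R)-3,5,7-trihydroxy-2-(4-hydroxyphenyl)chroman-8-yl]chroman-3,7-diol | Oc1ccc([C@H]2Oc3cc(O)ccc3[C@@H](c3c(O)cc(O)c4c3O[C@H](c3ccc(O)cc3)[C@H](O)C4)[C@@H]2O)cc1 | target

**Totals and risks**
Total step count: 5. Longest linear sequence: 3 steps (1 → 2 → 5 → 13; the branch 6 → 8 → 10 → 13 is equally long).

Enantiopurity is protected at the union: the enantiomer of 13 needs the minor antipode of both partners, and the mixed products are diastereomers removed in the final chromatography. Moderate ee in 2 or 10 therefore still gives 13 in high ee.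

Three steps most likely to fail:

Step 1. The free 4'- and 4-OH groups compete for the amine site of the catalyst, and the cyclisation is reversible, so conversion may be slow and the ee modest or eroding. The fallback sets out from 1 and comes back at 2. Compound 1 is cyclised without stereocontrol (NaOAc, EtOH/H2O, reflux) to the racemic flavanone, that is 2 together with (R)-liquiritigenin F1. The racemate is then submitted to a kinetic resolution by asymmetric transfer hydrogenation (RuCl(p-cymene)[(R,R)-TsDPEN], HCO2H/Et3N, ca. 55 % conversion). The matched enantiomer F1 is reduced, hydride anti to the aryl group, to cis-(2R,4R)-2-(4-hydroxyphenyl)chroman-4,7-diol F2, and unreacted 2 is recovered in high ee by chromatography.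

Step 4. The enol of 9 can add to unreduced flavylium, and a ketone with no directly attached aryl group may give poor facial control or incomplete dynamic resolution. The fallback sets out from 8 and comes back at 10. Compound 8 is hydrogenated over PtO2 (H2 1 atm, EtOH, rt), the cis-selective heterogeneous reduction of anthocyanidins, to the racemic 2,3-cis-flavan-3-ol, that is 10 together with (+)-epiafzelechin F3. The antipodes are separated by preparative HPLC on a cellulose tris(3,5-dimethylphenylcarbamate) phase to give 10.

Step 5. Protic ionisation gives only moderate 4α:4β and 8:6 selectivity, and borate and ethanol are present in the one-pot version.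

**Further compounds**
F1 | step 1 | (R)-liquiritigenin, (2R)-7-hydroxy-2-(4-hydroxyphenyl)chroman-4-one | O=C1C[C@H](c2ccc(O)cc2)Oc2cc(O)ccc12
F2 | step 1 | cis-(2R,4R)-2-(4-hydroxyphenyl)chroman-4,7-diol | O[C@@H]1C[C@H](c2ccc(O)cc2)Oc2cc(O)ccc12
F3 | step 4 | (+)-epiafzelechin, (2S,3S)-2-(4-hydroxyphenyl)chroman-3,5,7-triol | Oc1ccc(cc1)[C@@H]1Oc2cc(O)cc(O)c2C[C@@H]1O
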